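**Retrosynthetic overview**
- The strategy rests on the two aryl C4–O bonds that join each 3-methoxyphenyl (guaiacyl) ring on C2 and C5 of the oxolane to the oxygen on C8 of a (7R,8S) chain. Both are cut on the aryl side, giving a meso all-cis bis(aryl chloride) core and two equivalents of one enantiopure chain alcohol whose C8–O bond is never broken.
- The chain alcohol comes from methyl (S)-lactate (C8) and 4-bromo-1,2-dimethoxybenzene; C7 is set by chelation-controlled ketone reduction, and the benzylic oxygen is silylated.
- The core comes from 4-chloro-3-methoxybenzaldehyde: stilbene, then oxirane, then carbonyl ylide [3+2] cycloaddition with maleic anhydride, which sets all four ring stereocentres; the two carboxyl carbons are then reduced to methyl groups.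
- Ring order: oxirane (sacrificed), then the oxolane, the only ring built; the anhydride ring arrives with maleic anhydride and is opened by reduction.

Key step: step 13

Remark: the benzylic oxygen of the chain is carried as a triisopropylsilyl ether, because a smaller silyl group next to a free hydroxyl can undergo 1,2 O→O migration under hot carbonate base, which would scramble the position of the aryl ether.

**Route**

Step 1
Reactants: 1 4-chloro-3-methoxybenzaldehyde (two molecules)
Product: 2 (E)-1,2-bis(4-chloro-3-methoxyphenyl)ethene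
Conditions: TiCl4, Zn dust, THF, reflux
Reagents that add atoms: none
Why: McMurry reductive coupling of an aromatic aldehyde on low-valent titanium (pinacolate formation, then deoxygenation) should give the thermodynamically preferred E-stilbene, and aryl chlorides and methyl ethers are tolerated.

Step 2
Reactants: 2 (E)-1,2-bis(4-chloro-3-methoxyphenyl)ethene
Product: 3 trans-2,3-bis(4-chloro-3-methoxyphenyl)oxirane (racemic)
Conditions: mCPBA, NaHCO3, CH2Cl2, 0 °C to rt
Reagents that add atoms: mCPBA (3-chloroperoxybenzoic acid), OOC(=O)c1cccc(Cl)c1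
Why: Prilezhaev epoxidation transfers oxygen in a concerted syn fashion, so the E-alkene should give the trans-oxirane, which is racemic but loses its stereocentres in the next step, and with no para donor on the rings the buffered oxirane should not open.

Step 3
Reactants: 3 trans-2,3-bis(4-chloro-3-methoxyphenyl)oxirane; 4 maleic anhydride
Product: 6 all-cis meso 4,6-bis(4-chloro-3-methoxyphenyl)tetrahydrofuro[3,4-c]furan-1,3-dione, via carbonyl ylide 5 (not isolated)
Conditions: 1,4-dicyanonaphthalene (cat.), hν (Pyrex, λ > 300 nm), MeCN, rt, N2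
Reagents that add atoms: none
Why: Photoinduced electron transfer to singlet-excited 1,4-dicyanonaphthalene should trigger C–C cleavage of the oxirane radical cation and, after back electron transfer, give the planar exo,exo carbonyl ylide 5, which adds suprafacially to maleic anhydride in a 1,3-dipolar [3+2] cycloaddition that closes the oxolane ring; the ylide geometry sets the 2,5-cis aryl relationship, the cis-alkene sets the 3,4-cis relationship, and the endo approach (anhydride under the C–O–C unit) places the anhydride cis to both aryl groups, so all four stereocentres arise together as the meso all-cis array.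

Step 4
Reactants: 6 all-cis meso anhydride
Product: 7 all-cis (meso) [2,5-bis(4-chloro-3-methoxyphenyl)oxolane-3,4-diyl]dimethanol
Conditions: LiAlH4, THF, 0 °C to rt; then H2O, aq. NaOH
Reagents that add atoms: none
Why: Hydride reduction of the cyclic anhydride proceeds through the lactone to the 1,4-diol, the cis ring fusion holds C3 and C4 until both carbonyls are reduced, and aryl chlorides are inert to LiAlH4 at room temperature.

Step 5
Reactants: 7 all-cis (meso) diol
Product: 8 all-cis (meso) [2,5-bis(4-chloro-3-methoxyphenyl)oxolane-3,4-diyl]bis(methylene) dimethanesulfonate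
Conditions: MsCl, Et3N, CH2Cl2, 0 °C
Reagents that add atoms: methanesulfonyl chloride, CS(=O)(=O)Cl
Why: O-sulfonylation of the two primary alcohols through the sulfene is fast at 0 °C and should outrun cyclisation of a mono-mesylate to the fused bis-oxolane.

Step 6
Reactants: 8 all-cis (meso) bis-mesylate
Product: 9 (2S,3R,4S,5R)-2,5-bis(4-chloro-3-methoxyphenyl)-3,4-dimethyloxolane (meso, all-cis)
Conditions: LiBHEt3, THF, 0 °C to rt
Reagents that add atoms: none
Why: LiBHEt3 is a strong hydride nucleophile that displaces primary sulfonates by SN2 (reductive deoxygenation) to give the two methyl groups, and neither the aryl chlorides nor the ring stereocentres, which are not at the reacting carbons, should be affected.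

Step 7
Reactants: 10 methyl (S)-lactate
Product: 11 methyl (S)-2-(benzyloxy)propanoate
Conditions: benzyl 2,2,2-trichloroacetimidate, TfOH (cat.), cyclohexane–CH2Cl2, rt
Reagents that add atoms: benzyl 2,2,2-trichloroacetimidate, ClC(Cl)(Cl)C(=N)OCc1ccccc1
Why: Acid-catalysed O-benzylation with the trichloroacetimidate uses no base and therefore should not racemise the lactate α-centre.

Step 8
Reactants: 11 methyl (S)-2-(benzyloxy)propanoate
Product: 12 (S)-2-(benzyloxy)-N-methoxy-N-methylpropanamide
Conditions: MeNH(OMe)·HCl, i-PrMgCl, THF, −20 to 0 °C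
Reagents that add atoms: N,O-dimethylhydroxylamine hydrochloride, CNOC.Cl
Why: The chloromagnesium amide of N,O-dimethylhydroxylamine acylates with the ester (Weinreb amide formation) at low temperature, where the α-alkoxy stereocentre should be retained.

Step 9
Reactants: 12 (S)-2-(benzyloxy)-N-methoxy-N-methylpropanamide; 13 4-bromo-1,2-dimethoxybenzene
Product: 15 (S)-2-(benzyloxy)-1-(3,4-dimethoxyphenyl)propan-1-one, via 3,4-dimethoxyphenyllithium 14 (not isolated)
Conditions: 13, n-BuLi, THF, −78 °C; then 12, −78 to −40 °C; aq. NH4Cl
Reagents that add atoms: none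
Why: Bromine–lithium exchange gives the aryllithium, which adds once to the Weinreb amide because the N-methoxy chelate of the tetrahedral adduct survives until the quench (Weinreb ketone synthesis), and addition at −78 °C should outpace α-deprotonation so that the (S)-centre is kept.

Step 10
Reactants: 15 (S)-2-(benzyloxy)-1-(3,4-dimethoxyphenyl)propan-1-one
Product: 16 (1R,2S)-2-(benzyloxy)-1-(3,4-dimethoxyphenyl)propan-1-ol
Conditions: Zn(BH4)2, Et2O, −30 to 0 °C
Reagents that add atoms: none
Why: Chelation-controlled reduction, in which zinc binds the ketone and benzyloxy oxygens in a five-membered Cram chelate and hydride arrives from the face carrying the C2 hydrogen instead of the C2 methyl, should set the new carbinol centre as 1R, anti (erythro) to the 2S centre.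

Step 11
Reactants: 16 (1R,2S)-2-(benzyloxy)-1-(3,4-dimethoxyphenyl)propan-1-ol
Product: 17 [(1R,2S)-2-(benzyloxy)-1-(3,4-dimethoxyphenyl)propoxy]tri(propan-2-yl)silane
Conditions: TIPSOTf, 2,6-lutidine, CH2Cl2, −78 to 0 °C
Reagents that add atoms: triisopropylsilyl trifluoromethanesulfonate, CC(C)[Si](OS(=O)(=O)C(F)(F)F)(C(C)C)C(C)C
Why: O-silylation with a silyl triflate and a hindered pyridine base protects hindered secondary alcohols without ionising the benzylic carbinol, and the bulky triisopropylsilyl group is chosen because it resists 1,2 O→O migration in step 13.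

Step 12
Reactants: 17 [(1R,2S)-2-(benzyloxy)-1-(3,4-dimethoxyphenyl)propoxy]tri(propan-2-yl)silane
Product: 18 (1R,2S)-1-(3,4-dimethoxyphenyl)-1-[(triisopropylsilyl)oxy]propan-2-ol
Conditions: H2 (1 atm), Pd/C, EtOAc, rt
Reagents that add atoms: none
Why: Hydrogenolysis of the unsubstituted benzyl ether on palladium in a neutral aprotic solvent should be faster than cleavage of the hindered secondary benzylic C–O bond, whose silyloxy group is a poor leaving group, so the C2 hydroxyl is freed with both stereocentres intact.

Step 13
Reactants: 9 (2S,3R,4S,5R)-2,5-bis(4-chloro-3-methoxyphenyl)-3,4-dimethyloxolane (1 equiv); 18 (1R,2S)-1-(3,4-dimethoxyphenyl)-1-[(triisopropylsilyl)oxy]propan-2-ol (3 equiv)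
Product: 19 bis(triisopropylsilyl) ether of the target
Conditions: [(cinnamyl)PdCl]2 (5 mol %), RockPhos (12 mol %), Cs2CO3, toluene, 90 °C
Reagents that add atoms: none
Why: Zerovalent palladium carrying the bulky di-tert-butyl biaryl phosphine inserts into each aryl C4–Cl bond, carbonate-assisted exchange of chloride for the alkoxide of 18 gives an arylpalladium alkoxide, and C–O reductive elimination forms the aryl C4–O–C8 ether and returns zerovalent palladium. The closest known reaction type is the palladium-catalysed C–O cross-coupling of secondary alcohols with electron-rich, ortho-substituted aryl chlorides (Buchwald–Hartwig etherification). No ring is closed and no stereocentre is created: the C8–O bond of 18 is never broken, so the (1R,2S) chain is transferred with retention, and the four oxolane stereocentres are remote from the reaction and not epimerisable under carbonate. The selectivity needed is reductive elimination over β-hydride elimination of the hindered secondary alkoxide, which is secured by the large ligand and helped by the ortho-methoxy group, both of which crowd the metal; the choice between the two chain oxygens is secured by the non-migrating triisopropylsilyl ether on the benzylic oxygen. Because 9 is meso with two equivalent chlorides and both chains are the same enantiomer, the twofold coupling can give only one stereoisomer, and the excess of 18 drives the second coupling.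

Step 14
Reactants: 19 bis(triisopropylsilyl) ether of the target
Product: 20 target, CNP0116650.5
Conditions: Bu4NF, THF, 0 °C to rt; aq. NH4Cl
Reagents that add atoms: none
Why: Fluoride-induced desilylation, driven by the strong Si–F bond, should free both benzylic hydroxyls while leaving the aryl alkyl ethers, the oxolane and all eight stereocentres untouched.

**Compound list**
1 | 4-chloro-3-methoxybenzaldehyde | COc1cc(C=O)ccc1Cl | starting material
2 | (E)-1,2-bis(4-chloro-3-methoxyphenyl)ethene | COc1cc(/C=C/c2ccc(Cl)c(OC)c2)ccc1Cl | intermediate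
3 | trans-2,3-bis(4-chloro-3-methoxyphenyl)oxirane (racemic, one enantiomer drawn) | COc1cc([C@@H]2O[C@H]2c2ccc(Cl)c(OC)c2)ccc1Cl | intermediate
4 | maleic anhydride | O=C1OC(=O)C=C1 | starting material
5 | exo,exo carbonyl ylide, 1,3-bis(4-chloro-3-methoxyphenyl)-2-oxapropane-1,3-diyl zwitterion | COc1cc(/C=[O+]/[CH-]c2ccc(Cl)c(OC)c2)ccc1Cl | intermediate (not isolated)
6 | all-cis meso 4,6-bis(4-chloro-3-methoxyphenyl)tetrahydrofuro[3,4-c]furan-1,3-dione (aryl groups and anhydride on the same face of the oxolane) | COc1cc(ccc1Cl)[C@H]1O[C@@H](c2ccc(Cl)c(OC)c2)[C@H]2C(=O)OC(=O)[C@@H]12 | intermediate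
7 | all-cis (meso) [2,5-bis(4-chloro-3-methoxyphenyl)oxolane-3,4-diyl]dimethanol | COc1cc(ccc1Cl)[C@H]1O[C@@H](c2ccc(Cl)c(OC)c2)[C@@H](CO)[C@H]1CO | intermediate
8 | all-cis (meso) [2,5-bis(4-chloro-3-methoxyphenyl)oxolane-3,4-diyl]bis(methylene) dimethanesulfonate | COc1cc(ccc1Cl)[C@H]1O[C@@H](c2ccc(Cl)c(OC)c2)[C@@H](COS(C)(=O)=O)[C@H]1COS(C)(=O)=O | intermediate
9 | (2S,3R,4S,5R)-2,5-bis(4-chloro-3-methoxyphenyl)-3,4-dimethyloxolane (meso, all-cis) | COc1cc(ccc1Cl)[C@H]1O[C@@H](c2ccc(Cl)c(OC)c2)[C@@H](C)[C@H]1C | intermediate
10 | methyl (S)-lactate | C[C@H](O)C(=O)OC | starting material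
11 | methyl (S)-2-(benzyloxy)propanoate | C[C@H](OCc1ccccc1)C(=O)OC | intermediate
12 | (S)-2-(benzyloxy)-N-methoxy-N-methylpropanamide | C[C@H](OCc1ccccc1)C(=O)N(C)OC | intermediate
13 | 4-bromo-1,2-dimethoxybenzene | COc1ccc(Br)cc1OC | starting material
14 | 3,4-dimethoxyphenyllithium | [Li]c1ccc(OC)c(OC)c1 | intermediate (not isolated)
15 | (S)-2-(benzyloxy)-1-(3,4-dimethoxyphenyl)propan-1-one | COc1ccc(C(=O)[C@H](C)OCc2ccccc2)cc1OC | intermediate
16 | (1R,2S)-2-(benzyloxy)-1-(3,4-dimethoxyphenyl)propan-1-ol | COc1ccc([C@@H](O)[C@H](C)OCc2ccccc2)cc1OC | intermediate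
17 | [(1R,2S)-2-(benzyloxy)-1-(3,4-dimethoxyphenyl)propoxy]tri(propan-2-yl)silane | COc1ccc([C@@H](O[Si](C(C)C)(C(C)C)C(C)C)[C@H](C)OCc2ccccc2)cc1OC | intermediate
18 | (1R,2S)-1-(3,4-dimethoxyphenyl)-1-[(triisopropylsilyl)oxy]propan-2-ol | COc1ccc([C@@H](O[Si](C(C)C)(C(C)C)C(C)C)[C@H](C)O)cc1OC | intermediate
19 | bis(triisopropylsilyl) ether of the target: all-cis 3,4-dimethyloxolane whose C2 and C5 each carry a 3-methoxyphenyl ring O-linked at C4 to C2 of a (1R,2S)-1-(3,4-dimethoxyphenyl)-1-(triisopropylsilyloxy)propan-2-yl chain | COc1ccc([C@@H](O[Si](C(C)C)(C(C)C)C(C)C)[C@H](C)Oc2ccc([C@H]3O[C@@H](c4ccc(O[C@@H](C)[C@H](O[Si](C(C)C)(C(C)C)C(C)C)c5ccc(OC)c(OC)c5)c(OC)c4)[C@@H](C)[C@H]3C)cc2OC)cc1OC | intermediate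
20 | target CNP0116650.5: (2S,3R,4S,5R)-3,4-dimethyloxolane (all-cis) whose C2 and C5 each carry a 3-methoxyphenyl ring O-linked at C4 to C2 of a (1R,2S)-1-(3,4-dimethoxyphenyl)-1-hydroxypropan-2-yl chain | COc1ccc([C@@H](O)[C@H](C)Oc2ccc([C@H]3O[C@@H](c4ccc(O[C@@H](C)[C@H](O)c5ccc(OC)c(OC)c5)c(OC)c4)[C@@H](C)[C@H]3C)cc2OC)cc1OC | target

**Step count**
Total: 14 steps. Longest linear sequence: 8 steps (steps 1–6, 13, 14; the chain arm, steps 7–12, 13, 14, is equally long).

**Steps most likely to fail**

1. Step 13. β-Hydride elimination from the hindered palladium alkoxide may outrun C–O reductive elimination, which would reduce the aryl chloride and oxidise the chain alcohol, or the reaction may stall after the first coupling. The fallback forms the C8–O bonds instead of the aryl C4–O bonds. It sets out from 9, whose two chlorides are exchanged for hydroxyl (Pd2(dba)3, tBuXPhos, KOH, dioxane–H2O, 100 °C) to give all-cis (meso) 2,5-bis(4-hydroxy-3-methoxyphenyl)-3,4-dimethyloxolane F1. A twofold Mitsunobu reaction with commercial methyl (R)-lactate (PPh3, DIAD, THF) inverts the lactate carbon and should give the bis[(S)-2-aryloxypropanoate] dimethyl ester F2. MeNH(OMe)·HCl and i-PrMgCl convert it into the bis-Weinreb amide F3, and addition of 14 at −78 °C gives the bis(3,4-dimethoxyphenyl) ketone F4. Chelation-controlled reduction with Zn(BH4)2 should then give the two erythro carbinols, and the fallback comes back to the route at 20.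

2. Step 3. The endo and exo approaches of maleic anhydride to the ylide may not be well discriminated, so that the anhydride ends up trans to the aryl groups in part of the material. The fallback replaces kinetic endo control by substrate-directed hydrogenation. It sets out from 3, which is irradiated under the same sensitised conditions with dimethyl acetylenedicarboxylate to give dimethyl cis-2,5-bis(4-chloro-3-methoxyphenyl)-2,5-dihydrofuran-3,4-dicarboxylate F5. Hydrogenation over PtO2 (H2, 4 atm, EtOAc), which spares aryl chlorides, should deliver hydrogen to the face opposite both aryl groups and give all-cis dimethyl 2,5-bis(4-chloro-3-methoxyphenyl)oxolane-3,4-dicarboxylate F6. LiAlH4 reduction then comes back to the route at 7.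

3. Step 6. Hydride may attack sulfur instead of carbon, freeing an alkoxide that displaces the neighbouring mesylate and closes a fused bis-oxolane. The fallback replaces ionic hydride displacement by radical dehalogenation. It sets out from 8, which with NaI in butanone at reflux (Finkelstein exchange) should give all-cis (meso) 2,5-bis(4-chloro-3-methoxyphenyl)-3,4-bis(iodomethyl)oxolane F7. Bu3SnH and AIBN in toluene at 80 °C remove both iodides without touching the aryl chlorides, and the fallback comes back to the route at 9.

**Further compounds**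
F1 | step 13 | all-cis (meso) 2,5-bis(4-hydroxy-3-methoxyphenyl)-3,4-dimethyloxolane | COc1cc(ccc1O)[C@H]1O[C@@H](c2ccc(O)c(OC)c2)[C@@H](C)[C@H]1C
F2 | step 13 | dimethyl (2S,2'S)-2,2'-{(all-cis-3,4-dimethyloxolane-2,5-diyl)bis[(2-methoxy-4,1-phenylene)oxy]}dipropanoate | COC(=O)[C@H](C)Oc1ccc(cc1OC)[C@H]1O[C@@H](c2ccc(O[C@@H](C)C(=O)OC)c(OC)c2)[C@@H](C)[C@H]1C
F3 | step 13 | corresponding bis(N-methoxy-N-methylamide) of F2, both α-carbons S | CON(C)C(=O)[C@H](C)Oc1ccc(cc1OC)[C@H]1O[C@@H](c2ccc(O[C@@H](C)C(=O)N(C)OC)c(OC)c2)[C@@H](C)[C@H]1C
F4 | step 13 | bis-ketone: all-cis 3,4-dimethyloxolane whose C2 and C5 each carry a 3-methoxyphenyl ring O-linked at C4 to C2 of an (S)-1-(3,4-dimethoxyphenyl)-1-oxopropan-2-yl chain | COc1ccc(C(=O)[C@H](C)Oc2ccc([C@H]3O[C@@H](c4ccc(O[C@@H](C)C(=O)c5ccc(OC)c(OC)c5)c(OC)c4)[C@@H](C)[C@H]3C)cc2OC)cc1OC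
F5 | step 3 | dimethyl cis-2,5-bis(4-chloro-3-methoxyphenyl)-2,5-dihydrofuran-3,4-dicarboxylate (meso) | COc1cc(ccc1Cl)[C@H]1O[C@@H](c2ccc(Cl)c(OC)c2)C(C(=O)OC)=C1C(=O)OC
F6 | step 3 | all-cis (meso) dimethyl 2,5-bis(4-chloro-3-methoxyphenyl)oxolane-3,4-dicarboxylate | COc1cc(ccc1Cl)[C@H]1O[C@@H](c2ccc(Cl)c(OC)c2)[C@@H](C(=O)OC)[C@H]1C(=O)OC
F7 | step 6 | all-cis (meso) 2,5-bis(4-chloro-3-methoxyphenyl)-3,4-bis(iodomethyl)oxolane | COc1cc(ccc1Cl)[C@H]1O[C@@H](c2ccc(Cl)c(OC)c2)[C@@H](CI)[C@H]1CI
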